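The route rests on disconnecting the aryl ether O1–C8a of the pyran ring (ring C) of the lower catechin unit. C8a of its benzo ring (ring A) is meta to the C5 and C7 oxygens, so it maps onto the bromine of a 5-bromoresorcinol diether. A copper-catalysed intramolecular O-arylation of an acyclic (1R,2S)-bromo alcohol closes ring C without breaking the C2–O bond. The anti pattern set by auxiliary alkylation and chelation-controlled reduction therefore becomes the 2,3-trans flavan. The perbenzylated catechin is then grown upward by two C4→C8 Friedel–Crafts couplings with epicatechin and epiafzelechin electrophiles and debenzylated.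

Key step: step 8

Remark: flavan numbering (O1, C2–C4, C4a, C5–C8, C8a; benzo ring A, pyran ring C) is used for every unit and for the open-chain precursors of the lower unit; (−)-epicatechin, (−)-epiafzelechin, 1,3-bis(benzyloxy)-5-bromobenzene, 4-bromo-1,2-bis(benzyloxy)benzene and (R)-4-benzyl-3-[(benzyloxy)acetyl]oxazolidin-2-one are taken as catalogue compounds.

**Step 1**
Reactants: 1 1,3-bis(benzyloxy)-5-bromobenzene
Product: 3 2-bromo-4,6-bis(benzyloxy)benzaldehyde, via iminium chloride 2 (not isolated)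
Conditions: POCl3, DMF, 0 to 70 °C; then ice–water
Reagents that add atoms: N,N-dimethylformamide CN(C)C=O; water O
Why: Vilsmeier–Haack formylation, in which the chloroiminium ion should attack the position ortho to bromine and para to one benzyloxy group (the site between the two ethers is doubly flanked), as is usual for 5-substituted resorcinol diethers; water hydrolyses iminium 2.

**Step 2**
Reactants: 3 2-bromo-4,6-bis(benzyloxy)benzaldehyde
Product: 4 [2-bromo-4,6-bis(benzyloxy)phenyl]methanol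
Conditions: NaBH4, THF/MeOH, 0 °C
Reagents that add atoms: none
Why: Chemoselective hydride reduction of the aryl aldehyde, to which the aryl bromide and the benzyl ethers are inert.

**Step 3**
Reactants: 4 [2-bromo-4,6-bis(benzyloxy)phenyl]methanol
Product: 5 2-bromo-4,6-bis(benzyloxy)benzyl bromide
Conditions: CBr4, PPh3, CH2Cl2, 0 °C; used at once
Reagents that add atoms: carbon tetrabromide BrC(Br)(Br)Br
Why: Appel bromination under neutral conditions should convert the electron-rich benzylic alcohol into the bromide without acid that would ionise it.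

**Step 4**
Reactants: 6 (R)-4-benzyl-3-[(benzyloxy)acetyl]oxazolidin-2-one; 5 2-bromo-4,6-bis(benzyloxy)benzyl bromide
Product: 8 (R)-4-benzyl-3-[(S)-2-(benzyloxy)-3-(2-bromo-4,6-bis(benzyloxy)phenyl)propanoyl]oxazolidin-2-one, via sodium enolate 7 (not isolated)
Conditions: NaN(SiMe3)2, THF, −78 °C; then 5, −78 to −40 °C
Reagents that add atoms: none
Why: Evans asymmetric alkylation, in which the sodium-chelated Z-enolate 7 is alkylated by the reactive benzylic bromide on the face opposite the auxiliary benzyl group, setting the S configuration of the benzyloxy-bearing carbon (future C3).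

**Step 5**
Reactants: 8 (R)-4-benzyl-3-[(S)-2-(benzyloxy)-3-(2-bromo-4,6-bis(benzyloxy)phenyl)propanoyl]oxazolidin-2-one
Product: 9 (S)-2-(benzyloxy)-3-[2-bromo-4,6-bis(benzyloxy)phenyl]-N-methoxy-N-methylpropanamide
Conditions: MeNH(OMe)·HCl, AlMe3, CH2Cl2, 0 °C to rt; then H2O
Reagents that add atoms: N,O-dimethylhydroxylamine hydrochloride Cl.CNOC
Why: Aluminium amide transamination should cleave the imide at the exocyclic carbonyl to the Weinreb amide without epimerisation and release the auxiliary.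

**Step 6**
Reactants: 9 (S)-2-(benzyloxy)-3-[2-bromo-4,6-bis(benzyloxy)phenyl]-N-methoxy-N-methylpropanamide; 10 4-bromo-1,2-bis(benzyloxy)benzene
Product: 12 (S)-2-(benzyloxy)-1-[3,4-bis(benzyloxy)phenyl]-3-[2-bromo-4,6-bis(benzyloxy)phenyl]propan-1-one, via arylmagnesium bromide 11 (not isolated)
Conditions: 10, Mg, THF, 40 °C; then 9, THF, 0 °C; then H2O
Reagents that add atoms: none
Why: Weinreb ketone synthesis, in which Grignard reagent 11 adds once because the chelated tetrahedral intermediate survives until work-up, and the ring A aryl bromide is not exchanged by an arylmagnesium halide at 0 °C.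

**Step 7**
Reactants: 12 (S)-2-(benzyloxy)-1-[3,4-bis(benzyloxy)phenyl]-3-[2-bromo-4,6-bis(benzyloxy)phenyl]propan-1-one
Product: 13 (1R,2S)-2-(benzyloxy)-1-[3,4-bis(benzyloxy)phenyl]-3-[2-bromo-4,6-bis(benzyloxy)phenyl]propan-1-ol
Conditions: Zn(BH4)2, Et2O/CH2Cl2, −30 to 0 °C
Reagents that add atoms: none
Why: Cram-chelate controlled reduction, in which zinc bridges the carbonyl and α-benzyloxy oxygens and hydride arrives from the face of the α-hydrogen, should give the anti (1R,2S) alcohol that defines the future C2.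

**Step 8**
Reactants: 13 (1R,2S)-2-(benzyloxy)-1-[3,4-bis(benzyloxy)phenyl]-3-[2-bromo-4,6-bis(benzyloxy)phenyl]propan-1-ol
Product: 14 (2R,3S)-3,5,7-tris(benzyloxy)-2-[3,4-bis(benzyloxy)phenyl]chromane (3,5,7,3',4'-penta-O-benzyl-(+)-catechin)
Conditions: CuI (10 mol %), 3,4,7,8-tetramethyl-1,10-phenanthroline (20 mol %), Cs2CO3, toluene, 110 °C
Reagents that add atoms: none
Why: Ullmann-type intramolecular O-arylation: Cs2CO3 and phenanthroline-ligated monovalent copper give a copper alkoxide, which adds oxidatively into the ortho C–Br bond to a trivalent copper aryl alkoxide and then undergoes C–O reductive elimination. The closest known reaction type is the copper-catalysed cyclisation of 3-(2-bromoaryl)propan-1-ols to chromans. Ring C is closed in a six-membered exo mode by attack of O1 on C8a, the ring A carbon that is meta to both ether oxygens and so cannot be oxygenated by electrophilic or oxidative means. No stereocentre is formed: the carbinol C–O bond is never broken, so C2 keeps its R configuration and its anti relationship to the C3 benzyloxy group appears as 2,3-trans. The step needs chemoselectivity for the six-membered ether, which is secured because the only other oxygen within reach (on C3) is benzylated, so no dihydrobenzofuran can form, and because copper, unlike palladium, has little tendency to oxidise the benzylic alkoxide by β-hydride elimination.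

**Step 9**
Reactants: 15 (−)-epicatechin
Product: 16 5,7,3',4'-tetra-O-benzyl-(−)-epicatechin
Conditions: BnBr, K2CO3, DMF, 0 °C to rt
Reagents that add atoms: benzyl bromide BrCc1ccccc1
Why: Williamson benzylation of the four phenols under mild carbonate base should leave the less acidic C3 alcohol free and avoid base-induced C2 epimerisation.

**Step 10**
Reactants: 16 5,7,3',4'-tetra-O-benzyl-(−)-epicatechin
Product: 17 4β-(2-ethoxyethoxy)-5,7,3',4'-tetra-O-benzyl-(−)-epicatechin
Conditions: DDQ, 2-ethoxyethanol, CH2Cl2, rt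
Reagents that add atoms: 2-ethoxyethanol CCOCCO
Why: DDQ benzylic oxidation, in which hydride is abstracted from C4 (activated by the trioxygenated ring A) and the alcohol traps the cation trans to the C3 hydroxyl; this centre is ionised again in step 11.

**Step 11**
Reactants: 17 4β-(2-ethoxyethoxy)-5,7,3',4'-tetra-O-benzyl-(−)-epicatechin; 14 3,5,7,3',4'-penta-O-benzyl-(+)-catechin
Product: 18 5,7,3',4'-tetra-O-benzylepicatechin-(4β→8)-3,5,7,3',4'-penta-O-benzylcatechin
Conditions: Me3SiOTf (cat.), CH2Cl2, −78 °C; 14 in excess (recovered)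
Reagents that add atoms: none
Why: Friedel–Crafts type flavan coupling, in which the ring A stabilised C4 cation is attacked by C8 of 14 (ortho to O1, para to the C5 ether, less hindered than C6) from the face opposite the cis C2 aryl and C3 oxygen, giving the 3,4-trans (4β→8) bond while excess 14 suppresses self-condensation of 17.

**Step 12**
Reactants: 19 (−)-epiafzelechin
Product: 20 5,7,4'-tri-O-benzyl-(−)-epiafzelechin
Conditions: BnBr, K2CO3, DMF, 0 °C to rt
Reagents that add atoms: benzyl bromide BrCc1ccccc1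
Why: Williamson benzylation of the three phenols, selective over the C3 alcohol as in step 9.

**Step 13**
Reactants: 20 5,7,4'-tri-O-benzyl-(−)-epiafzelechin
Product: 21 4β-(2-ethoxyethoxy)-5,7,4'-tri-O-benzyl-(−)-epiafzelechin
Conditions: DDQ, 2-ethoxyethanol, CH2Cl2, rt
Reagents that add atoms: 2-ethoxyethanol CCOCCO
Why: DDQ benzylic oxidation at C4 with alcohol trapping trans to the C3 hydroxyl, as in step 10.

**Step 14**
Reactants: 21 4β-(2-ethoxyethoxy)-5,7,4'-tri-O-benzyl-(−)-epiafzelechin; 18 5,7,3',4'-tetra-O-benzylepicatechin-(4β→8)-3,5,7,3',4'-penta-O-benzylcatechin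
Product: 22 5,7,4'-tri-O-benzylepiafzelechin-(4β→8)-5,7,3',4'-tetra-O-benzylepicatechin-(4β→8)-3,5,7,3',4'-penta-O-benzylcatechin
Conditions: Me3SiOTf (cat.), CH2Cl2, −78 °C; 18 in excess (recovered)
Reagents that add atoms: none
Why: Friedel–Crafts type flavan coupling, in which C8 of the upper (epicatechin) unit of 18 is the most nucleophilic and least hindered arene site (C8 of the lower unit is substituted and both C6 positions are flanked by two benzyloxy groups) and attack anti to the C2 aryl and C3 oxygen should give the second 4β→8 bond.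

**Step 15**
Reactants: 22 5,7,4'-tri-O-benzylepiafzelechin-(4β→8)-5,7,3',4'-tetra-O-benzylepicatechin-(4β→8)-3,5,7,3',4'-penta-O-benzylcatechin
Product: 23 epiafzelechin-(4β→8)-epicatechin-(4β→8)-catechin (CNP0158921.1)
Conditions: H2 (1 atm), Pd(OH)2/C, THF/MeOH/H2O, rt
Reagents that add atoms: none
Why: Global hydrogenolysis of the twelve benzyl ethers under neutral conditions should leave the acid-labile interflavan bonds and the ring C ethers intact.

**Compound list**

1 | 1,3-bis(benzyloxy)-5-bromobenzene | Brc1cc(OCc2ccccc2)cc(OCc2ccccc2)c1 | starting material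
2 | [2-bromo-4,6-bis(benzyloxy)benzylidene]dimethyliminium chloride | C[N+](C)=Cc1c(Br)cc(OCc2ccccc2)cc1OCc1ccccc1.[Cl-] | intermediate (not isolated)
3 | 2-bromo-4,6-bis(benzyloxy)benzaldehyde | O=Cc1c(Br)cc(OCc2ccccc2)cc1OCc1ccccc1 | intermediate
4 | [2-bromo-4,6-bis(benzyloxy)phenyl]methanol | OCc1c(Br)cc(OCc2ccccc2)cc1OCc1ccccc1 | intermediate
5 | 2-bromo-4,6-bis(benzyloxy)benzyl bromide | BrCc1c(Br)cc(OCc2ccccc2)cc1OCc1ccccc1 | intermediate
6 | (R)-4-benzyl-3-[(benzyloxy)acetyl]oxazolidin-2-one | O=C(COCc1ccccc1)N1C(=O)OC[C@H]1Cc1ccccc1 | starting material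
7 | sodium Z-enolate of 6 | [Na+].[O-]/C(=C\OCc1ccccc1)N1C(=O)OC[C@H]1Cc1ccccc1 | intermediate (not isolated)
8 | (R)-4-benzyl-3-[(S)-2-(benzyloxy)-3-(2-bromo-4,6-bis(benzyloxy)phenyl)propanoyl]oxazolidin-2-one | O=C([C@@H](OCc1ccccc1)Cc1c(Br)cc(OCc2ccccc2)cc1OCc1ccccc1)N1C(=O)OC[C@H]1Cc1ccccc1 | intermediate
9 | (S)-2-(benzyloxy)-3-[2-bromo-4,6-bis(benzyloxy)phenyl]-N-methoxy-N-methylpropanamide | CON(C)C(=O)[C@@H](OCc1ccccc1)Cc1c(Br)cc(OCc2ccccc2)cc1OCc1ccccc1 | intermediate
10 | 4-bromo-1,2-bis(benzyloxy)benzene | Brc1ccc(OCc2ccccc2)c(OCc2ccccc2)c1 | starting material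
11 | [3,4-bis(benzyloxy)phenyl]magnesium bromide | Br[Mg]c1ccc(OCc2ccccc2)c(OCc2ccccc2)c1 | intermediate (not isolated)
12 | (S)-2-(benzyloxy)-1-[3,4-bis(benzyloxy)phenyl]-3-[2-bromo-4,6-bis(benzyloxy)phenyl]propan-1-one | O=C(c1ccc(OCc2ccccc2)c(OCc2ccccc2)c1)[C@@H](OCc1ccccc1)Cc1c(Br)cc(OCc2ccccc2)cc1OCc1ccccc1 | intermediate
13 | (1R,2S)-2-(benzyloxy)-1-[3,4-bis(benzyloxy)phenyl]-3-[2-bromo-4,6-bis(benzyloxy)phenyl]propan-1-ol (anti) | O[C@H](c1ccc(OCc2ccccc2)c(OCc2ccccc2)c1)[C@@H](OCc1ccccc1)Cc1c(Br)cc(OCc2ccccc2)cc1OCc1ccccc1 | intermediate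
14 | (2R,3S)-3,5,7-tris(benzyloxy)-2-[3,4-bis(benzyloxy)phenyl]chromane (penta-O-benzyl-(+)-catechin, 2,3-trans) | O(Cc1ccccc1)c1cc(OCc2ccccc2)c2c(c1)O[C@H](c1ccc(OCc3ccccc3)c(OCc3ccccc3)c1)[C@@H](OCc1ccccc1)C2 | intermediate
15 | (−)-epicatechin, (2R,3R) | Oc1ccc([C@H]2Oc3cc(O)cc(O)c3C[C@H]2O)cc1O | starting material
16 | 5,7,3',4'-tetra-O-benzyl-(−)-epicatechin | O(Cc1ccccc1)c1ccc([C@H]2Oc3cc(OCc4ccccc4)cc(OCc4ccccc4)c3C[C@H]2O)cc1OCc1ccccc1 | intermediate
17 | 4β-(2-ethoxyethoxy)-5,7,3',4'-tetra-O-benzyl-(−)-epicatechin (2,3-cis, 3,4-trans) | O(Cc1ccccc1)c1ccc([C@H]2Oc3cc(OCc4ccccc4)cc(OCc4ccccc4)c3[C@H](OCCOCC)[C@H]2O)cc1OCc1ccccc1 | intermediate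
18 | 5,7,3',4'-tetra-O-benzylepicatechin-(4β→8)-3,5,7,3',4'-penta-O-benzylcatechin (upper unit 2,3-cis-3,4-trans; lower unit 2R,3S) | c1c(OCc2ccccc2)cc(OCc2ccccc2)c2c1O[C@H](c1ccc(OCc3ccccc3)c(OCc3ccccc3)c1)[C@H](O)[C@H]2c1c(OCc2ccccc2)cc(OCc2ccccc2)c2c1O[C@H](c1ccc(OCc3ccccc3)c(OCc3ccccc3)c1)[C@@H](OCc1ccccc1)C2 | intermediate
19 | (−)-epiafzelechin, (2R,3R) | Oc1ccc([C@H]2Oc3cc(O)cc(O)c3C[C@H]2O)cc1 | starting material
20 | 5,7,4'-tri-O-benzyl-(−)-epiafzelechin | O(Cc1ccccc1)c1ccc([C@H]2Oc3cc(OCc4ccccc4)cc(OCc4ccccc4)c3C[C@H]2O)cc1 | intermediate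
21 | 4β-(2-ethoxyethoxy)-5,7,4'-tri-O-benzyl-(−)-epiafzelechin (2,3-cis, 3,4-trans) | O(Cc1ccccc1)c1ccc([C@H]2Oc3cc(OCc4ccccc4)cc(OCc4ccccc4)c3[C@H](OCCOCC)[C@H]2O)cc1 | intermediate
22 | 5,7,4'-tri-O-benzylepiafzelechin-(4β→8)-5,7,3',4'-tetra-O-benzylepicatechin-(4β→8)-3,5,7,3',4'-penta-O-benzylcatechin | O(Cc1ccccc1)c1ccc([C@H]2Oc3cc(OCc4ccccc4)cc(OCc4ccccc4)c3[C@H](c3c(OCc4ccccc4)cc(OCc4ccccc4)c4c3O[C@H](c3ccc(OCc5ccccc5)c(OCc5ccccc5)c3)[C@H](O)[C@H]4c3c(OCc4ccccc4)cc(OCc4ccccc4)c4c3O[C@H](c3ccc(OCc5ccccc5)c(OCc5ccccc5)c3)[C@@H](OCc3ccccc3)C4)[C@H]2O)cc1 | intermediate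
23 | epiafzelechin-(4β→8)-epicatechin-(4β→8)-catechin (CNP0158921.1) | Oc1ccc([C@H]2Oc3cc(O)cc(O)c3[C@H](c3c(O)cc(O)c4c3O[C@H](c3ccc(O)c(O)c3)[C@H](O)[C@H]4c3c(O)cc(O)c4c3O[C@H](c3ccc(O)c(O)c3)[C@@H](O)C4)[C@H]2O)cc1 | target

**Step count and risks**

Total step count: 15. Longest linear sequence: 11 steps (steps 1–8, 11, 14, 15).

Steps most likely to fail:

1. Step 8. Oxidative addition into the electron-rich, ortho-alkylated C–Br bond may be sluggish, so that oxidation of the benzylic alkoxide back to the ketone or hydrodebromination overtakes ring closure. The fallback sets out from 13 and comes back at 14, and replaces catalysis by elimination–addition. Compound 13 is treated with lithium 2,2,6,6-tetramethylpiperidide (3 equiv) in THF at −78 to 0 °C, which deprotonates the hydroxyl and then the ring A C–H flanked by bromine and a benzyloxy group. Loss of LiBr gives the lithium alkoxide of the 3,5-bis(benzyloxy)aryne F1. Its alkoxide should add to the proximal aryne carbon (C8a, meta to the neighbouring ether, as expected for 3-alkoxyarynes) in a six-membered closure, and the resulting C8 aryllithium is protonated to 14.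

2. Step 14. Over-condensation may occur, because electrophile 21 and product 22 each carry a free nucleophilic C8 and compete with 18 for the cation, together with minor attack at C6 sites. The fallback sets out from 21 and comes back at 23. Compound 21 is brominated at C8 (N-bromosuccinimide, CH2Cl2, −78 °C) to the capped electrophile 8-bromo-4β-(2-ethoxyethoxy)-5,7,4'-tri-O-benzylepiafzelechin F2, which can no longer act as a nucleophile at C8. Equimolar Me3SiOTf coupling with 18 should give the 8-bromo dodeca-O-benzyl trimer F3, whose upper unit cannot chain-extend. Hydrogenolysis over Pd(OH)2/C with Et3N present removes the bromine together with the twelve benzyl groups to give 23.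

3. Step 4. The electron-rich benzylic bromide 5 may ionise and self-alkylate before it meets the enolate, and the glycolate enolate may decompose if the alkylation has to be warmed. The fallback sets out from 1 and comes back at 9, and makes the ring A–CH2 bond with the arene as nucleophile.
   - Compound 1 is iodinated (N-iodosuccinimide, cat. CF3CO2H, MeCN) ortho to bromine to give 1-bromo-2-iodo-3,5-bis(benzyloxy)benzene F4.
   - Iodine–magnesium exchange (i-PrMgCl·LiCl, THF, −20 °C) gives [2-bromo-4,6-bis(benzyloxy)phenyl]magnesium chloride F5.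
   - F5 opens methyl (S)-glycidate at its CH2 terminus under CuI catalysis (−40 °C) to methyl (S)-3-[2-bromo-4,6-bis(benzyloxy)phenyl]-2-hydroxypropanoate F6.
   - O-Benzylation (BnBr, Ag2O, CH2Cl2) gives methyl (S)-2-(benzyloxy)-3-[2-bromo-4,6-bis(benzyloxy)phenyl]propanoate F7.
   - MeNH(OMe)·HCl with i-PrMgCl (THF, −20 °C) converts the ester into Weinreb amide 9.

**Further compounds**

F1 | step 8 | lithium (1R,2S)-2-(benzyloxy)-1-[3,4-bis(benzyloxy)phenyl]-3-[4,6-bis(benzyloxy)-2,3-didehydrophenyl]propan-1-olate (aryne, transient) | [Li+].[O-][C@H](c1ccc(OCc2ccccc2)c(OCc2ccccc2)c1)[C@@H](OCc1ccccc1)CC1=C(OCc2ccccc2)C=C(OCc2ccccc2)C#C1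
F2 | step 14 | 8-bromo-4β-(2-ethoxyethoxy)-5,7,4'-tri-O-benzylepiafzelechin | O(Cc1ccccc1)c1ccc([C@H]2Oc3c(Br)c(OCc4ccccc4)cc(OCc4ccccc4)c3[C@H](OCCOCC)[C@H]2O)cc1
F3 | step 14 | 8-bromo-5,7,4'-tri-O-benzylepiafzelechin-(4β→8)-5,7,3',4'-tetra-O-benzylepicatechin-(4β→8)-3,5,7,3',4'-penta-O-benzylcatechin | O(Cc1ccccc1)c1ccc([C@H]2Oc3c(Br)c(OCc4ccccc4)cc(OCc4ccccc4)c3[C@H](c3c(OCc4ccccc4)cc(OCc4ccccc4)c4c3O[C@H](c3ccc(OCc5ccccc5)c(OCc5ccccc5)c3)[C@H](O)[C@H]4c3c(OCc4ccccc4)cc(OCc4ccccc4)c4c3O[C@H](c3ccc(OCc5ccccc5)c(OCc5ccccc5)c3)[C@@H](OCc3ccccc3)C4)[C@H]2O)cc1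
F4 | step 4 | 1-bromo-2-iodo-3,5-bis(benzyloxy)benzene | Brc1cc(OCc2ccccc2)cc(OCc2ccccc2)c1I
F5 | step 4 | [2-bromo-4,6-bis(benzyloxy)phenyl]magnesium chloride | Cl[Mg]c1c(Br)cc(OCc2ccccc2)cc1OCc1ccccc1
F6 | step 4 | methyl (S)-3-[2-bromo-4,6-bis(benzyloxy)phenyl]-2-hydroxypropanoate | COC(=O)[C@@H](O)Cc1c(Br)cc(OCc2ccccc2)cc1OCc1ccccc1
F7 | step 4 | methyl (S)-2-(benzyloxy)-3-[2-bromo-4,6-bis(benzyloxy)phenyl]propanoate | COC(=O)[C@@H](OCc1ccccc1)Cc1c(Br)cc(OCc2ccccc2)cc1OCc1ccccc1
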